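The readings were computed for an exercise; the scatter is artificial.

In the flask you are asked about, the early readings climb steeper on a log-log plot than the late ones: the slope is 1.79 up to 1.50 min, then 1.18.

- gamma: solid monomer 5.0 × 10⁻⁴ M; initiator 2.5 µM; the very flask that is asked about, followed so far
- flask: solid monomer 5.0 × 10⁻⁴ M; initiator 2.5 µM; time 40 min

gamma run (percent of the solid monomer charged)

| time / min | monomer in chains / % |
|---|---|
| 0.250 | 0.6 |
| 0.500 | 2.5 |
| 0.833 | 5.8 |
| 1.50 | 17.8 |
| 3.00 | 40.4 |

(readings scatter by 1 percentage point)

- solid monomer is a solid; its amount is given per volume of the solution
- at the start none of the solid monomer is in solution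

1. the best time, 40 min at the latest, for monomer in chains
2. the amount of monomer in chains, in percent of the solid monomer charged, at that time

A slope near 2 means chains grow roughly as the square of time. From the reading at 1.50 min you get a clock, 3.56 min. This is the fill time, the time at which that square law, run on, reaches the whole charge.

Take two extreme versions of the flask. If chains are never lost, the whole charge ends in chains and the best time is late. If the bend is already the top, the best is the last reading, 40.4% at 3.00 min. The square law asks 71.0% there, so the reading already falls short. The allowed time is 11.3 fill times. My own estimate lies nearer the second extreme: the best time near one fill time.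

The forecast differs: 95% at 30 min, with the words “Nothing so far shows chain loss or a ceiling”.

The flask gives 40.5% at 3.02 min, which is 0.848 of a fill time, under this scheme:

    free monomer + initiator → living end + monomer in chains (k = 49.0 L mol⁻¹ s⁻¹)
    free monomer + living end → monomer in chains + living end, rate k2*[living end]*[free monomer] (k = 9100 L mol⁻¹ s⁻¹)
    solid monomer ⇌ free monomer, rate k3*(cs3 - [free monomer]) while solid is left; crystals form when [free monomer] > cs3 (solubility = 0.240 mM, k = 0.0650 s⁻¹)
    monomer in chains ⇌ isomer of the product (K = 17.0, k = 0.0110 s⁻¹)

In this flask monomer in chains stands at 5.56% at 40.0 min, and isomer of the product at 94.4%: kinetic against thermodynamic control. Now take the neighbour with 0.600 of the initiator. If the square-law coefficient follows the initiator, its fill time is 4.59 min. If the top stretches with that clock, the best stays 40.5%. If the top keeps its time, the best falls to 24.3%. Midway in logarithms lies 31.4%. The neighbour gives 33.3%.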